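**Plan**

1. Numbering: lactone C1(=O)–C5, chain C6–C18, oxolane O–C19–C20(Me)–C21H2–C22(Me), side arm C23–C24(OH). Cuts, in order: C13–C14 (diene σ-bond), C16–C17, then the oxolane bond C21–C22 (ring CH2 to the fully substituted ether carbon) and C18–C19; in the west half C2=C3, C4–C5, C6=C7 and C8=C9.
2. Key event: an alkylidene carbene generated at C21 from an acyclic methyl ketone (C20) inserts into the tertiary C22–H bond of a di-sec-alkyl ether. The enabling feature is the ring oxygen between C19 and C22: it activates the C22–H bond and holds it exactly 1,5 to the carbene carbon, so the oxolane ring and the quaternary C22 arise together, with retention.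
3. East, forward: (S)-butane-1,3-diol → glycolate ether → Ireland–Claisen (C18, C19) → lactone → methyl ketone → carbene ring closure → OH-directed hydrogenation (C20) → aldehyde → allenylzinc propargylation (C16) → hydrozirconation/Negishi union with the west iodide → C17 oxidation, desilylation.
4. West, forward: Evans alkylation (C10), Still–Gennari olefination (8Z), tandem oxidation–Wittig (6E), Brown anti-crotylation (C4, C5), acryloylation and ring-closing metathesis to the trans-lactone (second ring).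
5. Stereochemistry: C22 from (S)-butane-1,3-diol; C18/C19 by chirality transfer from (2S,3Z)-pent-3-en-2-ol; C20 by directed hydrogenation; C16 from (S)-pent-3-yn-2-yl mesylate; C10 from the oxazolidinone; C4/C5 from the Ipc2B reagent. The pivalate and the C20=C21 double bond are temporary helpers of the key step, removed in steps 11 and 12.

Key step: step 10

Remark: the target is taken exactly as drawn (4S,5R trans-lactone, 10R, 16R, 18R, 19R, 20R, 22R); the C17 carbinol configuration carried from step 15 to step 30 is of no consequence because C17 is oxidised in step 31.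

**Route**

Step 1
Reactants: 1 (S)-but-3-yn-2-ol
Product: 2 (S)-pent-3-yn-2-ol
Conditions: LiNH2 (2.1 equiv), liquid NH3, −33 °C; MeI (1.0 equiv); NH4Cl
Reagents that add atoms: iodomethane, CI
Why: The dilithium alkoxide–acetylide alkylates only at the far more nucleophilic acetylide carbon (alkynide alkylation), and no bond to the carbinol stereocentre is touched.

Step 2
Reactants: 2 (S)-pent-3-yn-2-ol
Product: 3 (2S,3Z)-pent-3-en-2-ol
Conditions: H2 (1 atm), Pd/CaCO3 poisoned with Pb(OAc)2, quinoline, pentane, 0 °C to rt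
Reagents that add atoms: none
Why: Lindlar semihydrogenation adds H2 syn to the alkyne and stops at the Z-alkene, the carbinol centre being unaffected.

Step 3
Reactants: 4 (S)-butane-1,3-diol
Product: 5 (2S)-4-(tert-butyldiphenylsilyloxy)butan-2-ol
Conditions: t-BuPh2SiCl (1.0 equiv), imidazole, CH2Cl2, 0 °C
Reagents that add atoms: tert-butyl(chloro)diphenylsilane, CC(C)(C)[Si](Cl)(c1ccccc1)c1ccccc1
Why: Silylation with the bulky chlorosilane discriminates the primary from the secondary hydroxyl (selective monoprotection).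

Step 4
Reactants: 5 (2S)-4-(tert-butyldiphenylsilyloxy)butan-2-ol; 6 bromoacetic acid
Product: 7 2-{[(2S)-4-(tert-butyldiphenylsilyloxy)butan-2-yl]oxy}acetic acid
Conditions: NaH (3 equiv), THF, 0 °C; BrCH2CO2H, 0 °C to rt; H3O+
Reagents that add atoms: none
Why: Williamson etherification of the secondary sodium alkoxide with sodium bromoacetate is an SN2 displacement at a primary carbon, so the future C22 centre keeps its S configuration because no bond to it is broken.

Step 5
Reactants: 7 the glycolic acid ether; 3 (2S,3Z)-pent-3-en-2-ol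
Product: 8 (2S,3Z)-pent-3-en-2-yl 2-{[(2S)-4-(tert-butyldiphenylsilyloxy)butan-2-yl]oxy}acetate
Conditions: EDCI·HCl, DMAP (cat.), CH2Cl2, 0 °C to rt
Reagents that add atoms: none
Why: Steglich-type carbodiimide esterification joins the acid and the secondary allylic alcohol under neutral conditions without touching either stereocentre or the Z-alkene.

Step 6
Reactants: 8 the glycolate ester
Product: 11 (2S,3S,4E)-2-{[(2S)-4-(tert-butyldiphenylsilyloxy)butan-2-yl]oxy}-3-methylhex-4-enoic acid, via silyl ketene acetal 9 (not isolated), via trimethylsilyl ester 10 (not isolated)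
Conditions: LiN(SiMe3)2, Me3SiCl, Et3N, THF, −78 °C to rt; 1 M HCl
Reagents that add atoms: none
Why: Ireland–Claisen rearrangement: chelation of lithium by the α-alkoxy oxygen gives the Z-ketene acetal 9, which rearranges through a chair transition state with the carbinol methyl equatorial, so the S centre and Z geometry of the allyl unit are transferred into C19 and C18 (methyl anti to the alkoxy group) and an E-alkene.

Step 7
Reactants: 11 the hexenoic acid
Product: 13 (3S,4S)-3-{[(2S)-4-(tert-butyldiphenylsilyloxy)butan-2-yl]oxy}-4-methyloxolan-2-one, via hydroxy acid 12 (not isolated)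
Conditions: O3, CH2Cl2/MeOH, −78 °C; NaBH4, −78 to 0 °C; 1 M HCl, then p-TsOH (cat.), CH2Cl2, rt
Reagents that add atoms: ozone, O=[O+][O-]
Why: Ozonolysis with borohydride work-up converts the propenyl group into the C17 hydroxymethyl group, and the γ-hydroxy acid 12 closes to the five-membered lactone on acidification with C18 and C19 untouched (cis on the ring).

Step 8
Reactants: 13 the lactone
Product: 14 (3S,4S)-5-hydroxy-4-methyl-3-{[(2S)-4-(tert-butyldiphenylsilyloxy)butan-2-yl]oxy}pentan-2-one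
Conditions: MeLi (1.05 equiv), THF, −78 °C; sat. NH4Cl at −78 °C
Reagents that add atoms: methyllithium, [Li]C
Why: One equivalent of MeLi adds once to the γ-lactone because the tetrahedral lithium hemiketal is stable at −78 °C and collapses to the γ-hydroxy methyl ketone only on work-up.

Step 9
Reactants: 14 the hydroxy ketone
Product: 15 (2S,3S)-2-methyl-4-oxo-3-{[(2S)-4-(tert-butyldiphenylsilyloxy)butan-2-yl]oxy}pentyl 2,2-dimethylpropanoate
Conditions: t-BuCOCl, pyridine, DMAP (cat.), CH2Cl2, 0 °C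
Reagents that add atoms: 2,2-dimethylpropanoyl chloride, CC(C)(C)C(Cl)=O
Why: Acylation of the primary alcohol installs a base-stable pivalate whose electron-withdrawing acyloxy group deactivates the neighbouring C17–H bonds toward carbene insertion in step 10.

Step 10
Reactants: 15 the keto pivalate
Product: 18 (2S)-2-[(2S,5S)-5-{2-(tert-butyldiphenylsilyloxy)ethyl}-3,5-dimethyl-2,5-dihydrofuran-2-yl]propyl 2,2-dimethylpropanoate, via diazoalkene 16 (not isolated), via alkylidene carbene 17 (not isolated)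
Conditions: Me3SiCHN2 (1.3 equiv), n-BuLi (1.25 equiv), THF, −78 °C; add 15; −78 to 0 °C
Reagents that add atoms: (trimethylsilyl)diazomethane, C[Si](C)(C)C=[N+]=[N-]
Why: Lithiated trimethylsilyldiazomethane adds to the methyl ketone, Peterson-type loss of Me3SiOLi gives the diazoalkene 16, and loss of N2 leaves the singlet alkylidene carbene 17, whose empty p orbital inserts concertedly into the C–H bond five atoms away. The closest known reaction type is the 1,5 C–H insertion of ketone-derived alkylidene carbenes into ether α-C–H bonds, which gives 2,5-dihydrofurans. The oxolane ring closes by this 1,5 insertion (five-membered ring, three-centre transition state in which C21 bonds to C22 while H shifts to C21), not by a polar exo or endo cyclisation. C22 becomes the quaternary stereocentre with retention, so it is controlled solely by the S-configured carbinol carbon of diol 4; C19 is not involved and C20 stays sp2 until step 12. The step needs site selectivity for the C22–H bond over the other bonds 1,5 to the carbene (C17–H2 and the C18 methyl) and over 1,2-shift to an alkyne; it is secured by the tertiary, oxygen-activated nature of C22–H (lone pair of the future ring oxygen), by the deactivating pivaloyloxy group at C17 and by the low migratory aptitude of alkyl groups.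

Step 11
Reactants: 18 the dihydrofuran pivalate
Product: 19 (2S)-2-[(2S,5S)-5-{2-(tert-butyldiphenylsilyloxy)ethyl}-3,5-dimethyl-2,5-dihydrofuran-2-yl]propan-1-ol
Conditions: i-Bu2AlH (2.5 equiv), CH2Cl2, −78 °C; aq. KNaC4H4O6
Reagents that add atoms: none
Why: i-Bu2AlH cleaves the pivalate reductively at low temperature while the silyl ether and the ring alkene are inert, freeing the C17 hydroxyl as a directing group.

Step 12
Reactants: 19 the dihydrofuran alcohol
Product: 20 (2S)-2-[(2R,3R,5R)-5-{2-(tert-butyldiphenylsilyloxy)ethyl}-3,5-dimethyloxolan-2-yl]propan-1-ol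
Conditions: H2 (1 atm), [Ir(cod)(PCy3)(py)]PF6 (5 mol %), CH2Cl2, rt
Reagents that add atoms: none
Why: Hydroxyl-directed homogeneous hydrogenation: the C17–OH binds the cationic iridium centre and H2 is delivered to the ring face that carries the C19 side chain, so the C20 methyl ends up trans to that chain (C20 R), while the silyloxyethyl arm on the other face cannot coordinate.

Step 13
Reactants: 20 the oxolane alcohol
Product: 21 (2R)-2-[(2R,3R,5R)-5-{2-(tert-butyldiphenylsilyloxy)ethyl}-3,5-dimethyloxolan-2-yl]propanal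
Conditions: Dess–Martin periodinane, NaHCO3, CH2Cl2, 0 °C to rt; used crude
Reagents that add atoms: none
Why: Dess–Martin oxidation gives the α-branched aldehyde under buffered, non-epimerising conditions.

Step 14
Reactants: 2 (S)-pent-3-yn-2-ol
Product: 22 (2S)-pent-3-yn-2-yl methanesulfonate
Conditions: MsCl, Et3N, CH2Cl2, −78 to 0 °C
Reagents that add atoms: methanesulfonyl chloride, CS(Cl)(=O)=O
Why: O-Sulfonylation forms only the O–S bond, so the propargylic centre is retained in the mesylate needed for the allenylmetal reagent.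

Step 15
Reactants: 21 the aldehyde; 22 (2S)-pent-3-yn-2-yl methanesulfonate
Product: 24 (2S,3R,4R)-2-[(2R,3R,5R)-5-{2-(tert-butyldiphenylsilyloxy)ethyl}-3,5-dimethyloxolan-2-yl]-4-methylhept-5-yn-3-ol, via allenylzinc 23 (not isolated)
Conditions: Pd(OAc)2 (5 mol %), PPh3 (5 mol %), Et2Zn (3 equiv), THF, −78 to −20 °C
Reagents that add atoms: none
Why: Marshall propargylation: zerovalent palladium formed in situ displaces the mesylate in an anti SN2' sense, transmetalation with Et2Zn gives the (M)-allenylzinc 23, and its cyclic SE2' addition to the aldehyde forms the C16–C17 bond on the face opposite to the departed mesylate, so C16 (R) is reagent-controlled and the anti-configured C17 carbinol is of no consequence.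

Step 16
Reactants: 24 the homopropargylic alcohol
Product: 25 triethylsilyl ether of 24 (C17–OSiEt3)
Conditions: Et3SiOTf, 2,6-lutidine, CH2Cl2, −78 °C
Reagents that add atoms: triethylsilyl trifluoromethanesulfonate, CC[Si](CC)(CC)OS(=O)(=O)C(F)(F)F
Why: Silyl triflate/lutidine silylation protects the hindered secondary alcohol so that it cannot direct the later hydrozirconation.

Step 17
Reactants: 26 methyl 2-[bis(2,2,2-trifluoroethoxy)phosphoryl]acetate
Product: 27 methyl 2-[bis(2,2,2-trifluoroethoxy)phosphoryl]butanoate (racemic)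
Conditions: NaH, EtI, THF/DMF, 0 °C to rt
Reagents that add atoms: iodoethane, CCI
Why: C-Alkylation of the sodium salt of the phosphonoacetate with a primary iodide gives the α-ethyl Still–Gennari reagent.

Step 18
Reactants: 28 (4S)-4-benzyl-3-propanoyl-1,3-oxazolidin-2-one; 29 3-bromoprop-1-yne
Product: 30 (4S)-4-benzyl-3-[(2R)-2-methylpent-4-ynoyl]-1,3-oxazolidin-2-one
Conditions: NaN(SiMe3)2, THF, −78 °C; HC≡CCH2Br, −78 to −40 °C
Reagents that add atoms: none
Why: Evans alkylation: the chelated Z-sodium enolate is attacked by the propargylic bromide on the face opposite the benzyl group, which sets the C10 centre.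

Step 19
Reactants: 30 the alkylated imide
Product: 31 (2R)-2-methylpent-4-yn-1-ol
Conditions: LiBH4, MeOH (1 equiv), Et2O, 0 °C
Reagents that add atoms: none
Why: LiBH4 reduces the exocyclic imide carbonyl selectively, releasing the auxiliary and the primary alcohol without epimerisation.

Step 20
Reactants: 31 (2R)-2-methylpent-4-yn-1-ol
Product: 33 (2R,4E)-5-iodo-2-methylpent-4-en-1-ol, via bis-zirconated alkenyl alkoxide 32 (not isolated)
Conditions: Cp2Zr(H)Cl (2.5 equiv), THF, rt; I2, 0 °C
Reagents that add atoms: iodine, II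
Why: Hydrozirconation–iodination: after the first equivalent has turned the OH into a zirconium alkoxide, Cp2Zr(H)Cl adds syn to the terminal alkyne with zirconium at the terminal carbon, and iodinolysis of the C–Zr bond with retention gives the E-vinyl iodide.

Step 21
Reactants: 33 the iodo alcohol
Product: 34 (2R,4E)-5-iodo-2-methylpent-4-enal
Conditions: Dess–Martin periodinane, NaHCO3, CH2Cl2, 0 °C; used crude
Reagents that add atoms: none
Why: Buffered Dess–Martin oxidation gives the α-methyl aldehyde without racemisation.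

Step 22
Reactants: 34 the aldehyde; 27 the α-ethyl phosphonate
Product: 35 methyl (2Z,4R,6E)-2-ethyl-7-iodo-4-methylhepta-2,6-dienoate
Conditions: 27, KN(SiMe3)2, 18-crown-6, THF, −78 °C; then 34
Reagents that add atoms: none
Why: Still–Gennari olefination: the electron-poor bis(trifluoroethyl) phosphonate with a dissociated potassium counter-ion eliminates rapidly from the kinetic adduct, giving the Z-trisubstituted enoate (ester cis to C10).

Step 23
Reactants: 35 the Z-enoate
Product: 36 (2Z,4R,6E)-2-ethyl-7-iodo-4-methylhepta-2,6-dien-1-ol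
Conditions: i-Bu2AlH (2.2 equiv), CH2Cl2, −78 °C
Reagents that add atoms: none
Why: i-Bu2AlH reduces the enoate 1,2 to the allylic alcohol, leaving the alkene geometry and the vinyl iodide intact.

Step 24
Reactants: 36 the allylic alcohol
Product: 38 (2E,4Z,6R,8E)-4-ethyl-9-iodo-N-methoxy-N,6-dimethylnona-2,4,8-trienamide, via Z-enal 37 (not isolated)
Conditions: MnO2 (activated, excess), Ph3P=CHC(O)N(OMe)Me, CH2Cl2, 40 °C
Reagents that add atoms: N-methoxy-N-methyl-2-(triphenylphosphoranylidene)acetamide, CON(C)C(=O)C=P(c1ccccc1)(c1ccccc1)c1ccccc1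
Why: Tandem oxidation–Wittig: MnO2 oxidises the allylic alcohol and the stabilised ylide traps the sensitive Z-enal 37 as it forms, giving the new C6=C7 bond E.

Step 25
Reactants: 38 the trienyl Weinreb amide
Product: 39 (2E,4Z,6R,8E)-4-ethyl-9-iodo-6-methylnona-2,4,8-trienal
Conditions: i-Bu2AlH (1.2 equiv), THF, −78 °C; aq. KNaC4H4O6
Reagents that add atoms: none
Why: i-Bu2AlH reduces the Weinreb amide to a chelated hemiaminal that releases the aldehyde only on work-up, so no over-reduction occurs.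

Step 26
Reactants: 39 the trienal
Product: 40 (3S,4R,5E,7Z,9R,11E)-7-ethyl-12-iodo-3,9-dimethyldodeca-1,5,7,11-tetraen-4-ol
Conditions: (E)-but-2-ene, KOt-Bu, n-BuLi, THF, −78 to −45 °C; (−)-Ipc2BOMe, −78 °C; BF3·OEt2; 39, −78 °C; NaBO3·4H2O, rt
Reagents that add atoms: (E)-but-2-ene, C/C=C/C
Why: Brown crotylboration: the (E)-crotylborane from (−)-Ipc2BOMe (the enantiomer derived from (+)-α-pinene) adds 1,2 to the aldehyde through a chair Zimmerman–Traxler transition state, the E geometry giving the anti C4/C5 relationship and the isopinocampheyl groups selecting the aldehyde face (4S,5R).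

Step 27
Reactants: 40 the homoallylic alcohol
Product: 41 prop-2-enoate ester of 40
Conditions: CH2=CHCOCl, i-Pr2NEt, CH2Cl2, −78 to 0 °C
Reagents that add atoms: prop-2-enoyl chloride, C=CC(Cl)=O
Why: O-Acylation of the secondary alcohol with acryloyl chloride installs the second terminal alkene for ring closure.

Step 28
Reactants: 41 the acrylate
Product: 42 (5S,6R)-6-[(1E,3Z,5R,7E)-3-ethyl-8-iodo-5-methylocta-1,3,7-trienyl]-5-methyl-5,6-dihydro-2H-pyran-2-one
Conditions: (H2IMes)(PCy3)Cl2Ru=CHPh (second-generation Grubbs catalyst, 5 mol %), CH2Cl2 (2 mM), 40 °C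
Reagents that add atoms: none
Why: Ring-closing metathesis joins the two terminal alkenes (vinyl and acrylate) to the six-membered α,β-unsaturated lactone with loss of ethene, the internal conjugated alkenes and the vinyl iodide being far less reactive.

Step 29
Reactants: 25 the silyl-protected alkyne; 42 the west vinyl iodide
Product: 45 protected coupling product (target skeleton with C17–OSiEt3 in place of C=O and C24–OSi(t-Bu)Ph2; 12E,14E), via alkenylzirconocene chloride 43 (not isolated), via alkenylzinc chloride 44 (not isolated)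
Conditions: 25 (1.3 equiv), Cp2Zr(H)Cl (1.6 equiv), THF, 50 °C; ZnCl2, 0 °C; 42, Pd(PPh3)4 (5 mol %), rt
Reagents that add atoms: none
Why: Hydrozirconation–Negishi coupling: syn addition of Zr–H places zirconium on the less hindered methyl-bearing alkyne carbon (C14), and exchange to zinc and palladium-catalysed coupling with the vinyl iodide proceed with retention at both sp2 carbons, giving the (12E,14E)-diene under neutral conditions that spare the lactone.

Step 30
Reactants: 45 the protected coupling product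
Product: 46 C17 alcohol (C24 still tert-butyldiphenylsilyl-protected)
Conditions: HF·pyridine, pyridine, THF, 0 °C
Reagents that add atoms: none
Why: Buffered HF·pyridine removes the secondary triethylsilyl ether much faster than the primary tert-butyldiphenylsilyl ether (selective desilylation).

Step 31
Reactants: 46 the C17 alcohol
Product: 47 C24-O-tert-butyldiphenylsilyl ether of the target (C17 ketone)
Conditions: Dess–Martin periodinane, NaHCO3, CH2Cl2, 0 °C
Reagents that add atoms: none
Why: Buffered Dess–Martin oxidation converts the C17 carbinol to the ketone without epimerising the flanking C16 and C18 centres.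

Step 32
Reactants: 47 the silyl ether
Product: 48 (5S,6R)-6-[(1E,3Z,5R,7E,9E,11R,13R)-3-ethyl-13-[(2R,3R,5R)-5-(2-hydroxyethyl)-3,5-dimethyloxolan-2-yl]-5,9,11-trimethyl-12-oxotetradeca-1,3,7,9-tetraenyl]-5-methyl-5,6-dihydro-2H-pyran-2-one (target)
Conditions: HF·pyridine (excess), THF, rt
Reagents that add atoms: none
Why: HF·pyridine cleaves the primary silyl ether under mildly acidic, non-basic conditions, which avoids epimerisation α to the ketone, β-elimination of the ring oxygen and lactone opening.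

**Compound list**

1 | (S)-but-3-yn-2-ol | C#C[C@H](C)O | starting material
2 | (S)-pent-3-yn-2-ol | CC#C[C@H](C)O | intermediate
3 | (2S,3Z)-pent-3-en-2-ol | C/C=C\[C@H](C)O | intermediate
4 | (S)-butane-1,3-diol | C[C@H](O)CCO | starting material
5 | (2S)-4-(tert-butyldiphenylsilyloxy)butan-2-ol | C[C@H](O)CCO[Si](c1ccccc1)(c1ccccc1)C(C)(C)C | intermediate
6 | bromoacetic acid | OC(=O)CBr | starting material
7 | 2-{[(2S)-4-(tert-butyldiphenylsilyloxy)butan-2-yl]oxy}acetic acid | OC(=O)CO[C@@H](C)CCO[Si](c1ccccc1)(c1ccccc1)C(C)(C)C | intermediate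
8 | (2S,3Z)-pent-3-en-2-yl 2-{[(2S)-4-(tert-butyldiphenylsilyloxy)butan-2-yl]oxy}acetate | C/C=C\[C@H](C)OC(=O)CO[C@@H](C)CCO[Si](c1ccccc1)(c1ccccc1)C(C)(C)C | intermediate
9 | (Z)-trimethylsilyl ketene acetal of 8 (Me3SiO cis to the sec-alkoxy group) | C/C=C\[C@H](C)O/C(O[Si](C)(C)C)=C/O[C@@H](C)CCO[Si](c1ccccc1)(c1ccccc1)C(C)(C)C | intermediate
10 | trimethylsilyl ester of acid 11 | C/C=C/[C@H](C)[C@@H](C(=O)O[Si](C)(C)C)O[C@@H](C)CCO[Si](c1ccccc1)(c1ccccc1)C(C)(C)C | intermediate
11 | (2S,3S,4E)-2-{[(2S)-4-(tert-butyldiphenylsilyloxy)butan-2-yl]oxy}-3-methylhex-4-enoic acid | C/C=C/[C@H](C)[C@@H](C(=O)O)O[C@@H](C)CCO[Si](c1ccccc1)(c1ccccc1)C(C)(C)C | intermediate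
12 | (2S,3S)-4-hydroxy-3-methyl-2-{[(2S)-4-(tert-butyldiphenylsilyloxy)butan-2-yl]oxy}butanoic acid | OC[C@H](C)[C@@H](C(=O)O)O[C@@H](C)CCO[Si](c1ccccc1)(c1ccccc1)C(C)(C)C | intermediate
13 | (3S,4S)-3-{[(2S)-4-(tert-butyldiphenylsilyloxy)butan-2-yl]oxy}-4-methyloxolan-2-one (cis) | C[C@H]1COC(=O)[C@H]1O[C@@H](C)CCO[Si](c2ccccc2)(c2ccccc2)C(C)(C)C | intermediate
14 | (3S,4S)-5-hydroxy-4-methyl-3-{[(2S)-4-(tert-butyldiphenylsilyloxy)butan-2-yl]oxy}pentan-2-one | OC[C@H](C)[C@@H](C(C)=O)O[C@@H](C)CCO[Si](c1ccccc1)(c1ccccc1)C(C)(C)C | intermediate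
15 | (2S,3S)-2-methyl-4-oxo-3-{[(2S)-4-(tert-butyldiphenylsilyloxy)butan-2-yl]oxy}pentyl 2,2-dimethylpropanoate | CC(C)(C)C(=O)OC[C@H](C)[C@@H](C(C)=O)O[C@@H](C)CCO[Si](c1ccccc1)(c1ccccc1)C(C)(C)C | intermediate
16 | diazoalkene from 15 (C20=C21=N2) | CC(C)(C)C(=O)OC[C@H](C)[C@@H](C(C)=C=[N+]=[N-])O[C@@H](C)CCO[Si](c1ccccc1)(c1ccccc1)C(C)(C)C | intermediate
17 | alkylidene carbene from 15 (divalent C21) | CC(C)(C)C(=O)OC[C@H](C)[C@@H](C(C)=[C])O[C@@H](C)CCO[Si](c1ccccc1)(c1ccccc1)C(C)(C)C | intermediate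
18 | (2S)-2-[(2S,5S)-5-{2-(tert-butyldiphenylsilyloxy)ethyl}-3,5-dimethyl-2,5-dihydrofuran-2-yl]propyl 2,2-dimethylpropanoate | CC(C)(C)C(=O)OC[C@H](C)[C@@H]1O[C@@](C)(CCO[Si](c2ccccc2)(c2ccccc2)C(C)(C)C)C=C1C | intermediate
19 | (2S)-2-[(2S,5S)-5-{2-(tert-butyldiphenylsilyloxy)ethyl}-3,5-dimethyl-2,5-dihydrofuran-2-yl]propan-1-ol | OC[C@H](C)[C@@H]1O[C@@](C)(CCO[Si](c2ccccc2)(c2ccccc2)C(C)(C)C)C=C1C | intermediate
20 | (2S)-2-[(2R,3R,5R)-5-{2-(tert-butyldiphenylsilyloxy)ethyl}-3,5-dimethyloxolan-2-yl]propan-1-ol | OC[C@H](C)[C@@H]1O[C@@](C)(CCO[Si](c2ccccc2)(c2ccccc2)C(C)(C)C)C[C@H]1C | intermediate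
21 | (2R)-2-[(2R,3R,5R)-5-{2-(tert-butyldiphenylsilyloxy)ethyl}-3,5-dimethyloxolan-2-yl]propanal | O=C[C@H](C)[C@@H]1O[C@@](C)(CCO[Si](c2ccccc2)(c2ccccc2)C(C)(C)C)C[C@H]1C | intermediate
22 | (2S)-pent-3-yn-2-yl methanesulfonate | CC#C[C@H](C)OS(C)(=O)=O | intermediate
23 | (M)-ethyl(penta-2,3-dien-2-yl)zinc | C[CH]=[C@]=C(C)[Zn]CC | intermediate
24 | (2S,3R,4R)-2-[(2R,3R,5R)-5-{2-(tert-butyldiphenylsilyloxy)ethyl}-3,5-dimethyloxolan-2-yl]-4-methylhept-5-yn-3-ol | CC#C[C@@H](C)[C@@H](O)[C@H](C)[C@@H]1O[C@@](C)(CCO[Si](c2ccccc2)(c2ccccc2)C(C)(C)C)C[C@H]1C | intermediate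
25 | triethylsilyl ether of 24 | CC#C[C@@H](C)[C@@H](O[Si](CC)(CC)CC)[C@H](C)[C@@H]1O[C@@](C)(CCO[Si](c2ccccc2)(c2ccccc2)C(C)(C)C)C[C@H]1C | intermediate
26 | methyl 2-[bis(2,2,2-trifluoroethoxy)phosphoryl]acetate | COC(=O)CP(=O)(OCC(F)(F)F)OCC(F)(F)F | starting material
27 | methyl 2-[bis(2,2,2-trifluoroethoxy)phosphoryl]butanoate (racemic) | CCC(C(=O)OC)P(=O)(OCC(F)(F)F)OCC(F)(F)F | intermediate
28 | (4S)-4-benzyl-3-propanoyl-1,3-oxazolidin-2-one | CCC(=O)N1C(=O)OC[C@@H]1Cc1ccccc1 | starting material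
29 | 3-bromoprop-1-yne | C#CCBr | starting material
30 | (4S)-4-benzyl-3-[(2R)-2-methylpent-4-ynoyl]-1,3-oxazolidin-2-one | C#CC[C@@H](C)C(=O)N1C(=O)OC[C@@H]1Cc1ccccc1 | intermediate
31 | (2R)-2-methylpent-4-yn-1-ol | C#CC[C@@H](C)CO | intermediate
32 | (E)-alkenylzirconocene chloride of 31, oxygen also bound to Cp2ZrCl | Cl[Zr](C1C=CC=C1)(C1C=CC=C1)/C=C/C[C@@H](C)CO[Zr](Cl)(C1C=CC=C1)C1C=CC=C1 | intermediate
33 | (2R,4E)-5-iodo-2-methylpent-4-en-1-ol | I/C=C/C[C@@H](C)CO | intermediate
34 | (2R,4E)-5-iodo-2-methylpent-4-enal | I/C=C/C[C@@H](C)C=O | intermediate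
35 | methyl (2Z,4R,6E)-2-ethyl-7-iodo-4-methylhepta-2,6-dienoate | CCC(=C/[C@H](C)C/C=C/I)/C(=O)OC | intermediate
36 | (2Z,4R,6E)-2-ethyl-7-iodo-4-methylhepta-2,6-dien-1-ol | CCC(=C/[C@H](C)C/C=C/I)/CO | intermediate
37 | (2Z,4R,6E)-2-ethyl-7-iodo-4-methylhepta-2,6-dienal | CCC(=C/[C@H](C)C/C=C/I)/C=O | intermediate
38 | (2E,4Z,6R,8E)-4-ethyl-9-iodo-N-methoxy-N,6-dimethylnona-2,4,8-trienamide | CCC(=C/[C@H](C)C/C=C/I)/C=C/C(=O)N(C)OC | intermediate
39 | (2E,4Z,6R,8E)-4-ethyl-9-iodo-6-methylnona-2,4,8-trienal | CCC(=C/[C@H](C)C/C=C/I)/C=C/C=O | intermediate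
40 | (3S,4R,5E,7Z,9R,11E)-7-ethyl-12-iodo-3,9-dimethyldodeca-1,5,7,11-tetraen-4-ol | CCC(=C/[C@H](C)C/C=C/I)/C=C/[C@@H](O)[C@@H](C)C=C | intermediate
41 | prop-2-enoate of 40 | CCC(=C/[C@H](C)C/C=C/I)/C=C/[C@@H](OC(=O)C=C)[C@@H](C)C=C | intermediate
42 | (5S,6R)-6-[(1E,3Z,5R,7E)-3-ethyl-8-iodo-5-methylocta-1,3,7-trienyl]-5-methyl-5,6-dihydro-2H-pyran-2-one | CCC(=C/[C@H](C)C/C=C/I)/C=C/[C@H]1OC(=O)C=C[C@@H]1C | intermediate
43 | (E)-alkenylzirconocene chloride from 25 (Zr on C14) | Cl[Zr](C1C=CC=C1)(C1C=CC=C1)/C(C)=C/[C@@H](C)[C@@H](O[Si](CC)(CC)CC)[C@H](C)[C@@H]1O[C@@](C)(CCO[Si](c2ccccc2)(c2ccccc2)C(C)(C)C)C[C@H]1C | intermediate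
44 | (E)-alkenylzinc chloride from 25 (Zn on C14) | Cl[Zn]/C(C)=C/[C@@H](C)[C@@H](O[Si](CC)(CC)CC)[C@H](C)[C@@H]1O[C@@](C)(CCO[Si](c2ccccc2)(c2ccccc2)C(C)(C)C)C[C@H]1C | intermediate
45 | protected coupling product (C17–OSiEt3, C24–OSi(t-Bu)Ph2; stereocentres as in 25 and 42; 6E,8Z,12E,14E) | CCC(=C/[C@H](C)C/C=C/C(C)=C/[C@@H](C)[C@@H](O[Si](CC)(CC)CC)[C@H](C)[C@@H]1O[C@@](C)(CCO[Si](c2ccccc2)(c2ccccc2)C(C)(C)C)C[C@H]1C)/C=C/[C@H]1OC(=O)C=C[C@@H]1C | intermediate
46 | C17 alcohol (17R) with C24–OSi(t-Bu)Ph2 | CCC(=C/[C@H](C)C/C=C/C(C)=C/[C@@H](C)[C@@H](O)[C@H](C)[C@@H]1O[C@@](C)(CCO[Si](c2ccccc2)(c2ccccc2)C(C)(C)C)C[C@H]1C)/C=C/[C@H]1OC(=O)C=C[C@@H]1C | intermediate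
47 | C24-O-tert-butyldiphenylsilyl ether of the target | CCC(=C/[C@H](C)C/C=C/C(C)=C/[C@@H](C)C(=O)[C@H](C)[C@@H]1O[C@@](C)(CCO[Si](c2ccccc2)(c2ccccc2)C(C)(C)C)C[C@H]1C)/C=C/[C@H]1OC(=O)C=C[C@@H]1C | intermediate
48 | (5S,6R)-6-[(1E,3Z,5R,7E,9E,11R,13R)-3-ethyl-13-[(2R,3R,5R)-5-(2-hydroxyethyl)-3,5-dimethyloxolan-2-yl]-5,9,11-trimethyl-12-oxotetradeca-1,3,7,9-tetraenyl]-5-methyl-5,6-dihydro-2H-pyran-2-one | CCC(=C/[C@H](C)C/C=C/C(C)=C/[C@@H](C)C(=O)[C@H](C)[C@@H]1O[C@@](C)(CCO)C[C@H]1C)/C=C/[C@H]1OC(=O)C=C[C@@H]1C | target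

**Count and risks**

Total step count: 32. Longest linear sequence: 17 steps (4 → 48 through steps 3–13, 15, 16 and 29–32; the west branch is 15 steps, 18–28 then 29–32).

Steps most likely to fail:

Step 10 (key step). The carbene may be diverted: 1,2-shift to an alkyne, insertion into the C17–H bonds, or prior enolisation of the α-alkoxy ketone by the basic reagent with epimerisation at C19. Ring closure would then be inefficient. The fallback uses a metal carbenoid instead of the free carbene and sets out from 15. Trifluoroacetylation of the kinetic methyl enolate (LiN(SiMe3)2, CF3CO2CH2CF3, THF, −78 °C) would give the trifluoroacetyl ketone F1, and diazo transfer (MsN3, Et3N, aqueous MeCN) the α-diazo ketone F2. Rh2(OAc)4 (1 mol %, CH2Cl2, rt) should effect carbenoid 1,5 C–H insertion into the same tertiary ether C–H bond, again with retention, giving the oxolan-3-one F3 (C20 ketone). Non-basic methylenation (Zn, CH2Br2, TiCl4, THF) would give the 3-methylene oxolane pivalate F4, and i-Bu2AlH the alcohol F5. Hydroxyl-directed hydrogenation as in step 12 then sets C20, and the fallback comes back to the route at 20.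

Step 12. Hydroxyl direction through the six-membered chelate may be too weak, so that H2 is delivered from the wrong ring face, or iridium may shift the double bond toward C19. The fallback works under thermodynamic control and sets out from 18. Hydroboration–oxidation (BH3·THF; NaBO3) would give the C21 alcohols F6 as a mixture. Dess–Martin oxidation and equilibration with DBU (toluene, rt) would give the C21 ketone F7, in which the now epimerisable C20 methyl should settle trans to the C19 side chain. Condensation with TsNHNH2 would give the tosylhydrazone F8, and reduction with catecholborane followed by NaOAc·3H2O the saturated pivalate F9. i-Bu2AlH as in step 11 then gives 20, where the fallback rejoins the route.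

Step 29. Regiocontrol in the hydrozirconation of the internal alkyne may be incomplete, or residual zirconium hydride may attack the lactone partner in the one-pot operation. The fallback is a stepwise Stille coupling and sets out from 25. Hydrozirconation and iodinolysis (Cp2Zr(H)Cl, THF, 50 °C; I2) would give the vinyl iodide F10, which is purified. Iodine–lithium exchange and stannylation (t-BuLi, Et2O, −78 °C; Me3SnCl) would give the vinylstannane F11. Coupling with 42 (Pd(PPh3)4, copper thiophene-2-carboxylate CuO2CC4H3S, [Bu4N][Ph2PO2], DMF, rt) gives 45, where it comes back to the route.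

**Further compounds**

F1 | step 10 | trifluoroacetyl ketone from 15 (C21 acylated) | CC(C)(C)C(=O)OC[C@H](C)[C@@H](C(=O)CC(=O)C(F)(F)F)O[C@@H](C)CCO[Si](c1ccccc1)(c1ccccc1)C(C)(C)C
F2 | step 10 | α-diazo ketone (diazo on C21) | CC(C)(C)C(=O)OC[C@H](C)[C@@H](C(=O)C=[N+]=[N-])O[C@@H](C)CCO[Si](c1ccccc1)(c1ccccc1)C(C)(C)C
F3 | step 10 | oxolan-3-one pivalate (C20 ketone, C22 quaternary) | CC(C)(C)C(=O)OC[C@H](C)[C@@H]1O[C@@](C)(CCO[Si](c2ccccc2)(c2ccccc2)C(C)(C)C)CC1=O
F4 | step 10 | 3-methylene oxolane pivalate | CC(C)(C)C(=O)OC[C@H](C)[C@@H]1O[C@@](C)(CCO[Si](c2ccccc2)(c2ccccc2)C(C)(C)C)CC1=C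
F5 | step 10 | 3-methylene oxolane alcohol | OC[C@H](C)[C@@H]1O[C@@](C)(CCO[Si](c2ccccc2)(c2ccccc2)C(C)(C)C)CC1=C
F6 | step 12 | C21 alcohols from hydroboration of 18 (mixture at C20 and C21) | CC(C)(C)C(=O)OC[C@H](C)[C@@H]1O[C@@](C)(CCO[Si](c2ccccc2)(c2ccccc2)C(C)(C)C)C(O)C1C
F7 | step 12 | C21 ketone with C20 methyl trans to the C19 side chain | CC(C)(C)C(=O)OC[C@H](C)[C@@H]1O[C@@](C)(CCO[Si](c2ccccc2)(c2ccccc2)C(C)(C)C)C(=O)[C@H]1C
F8 | step 12 | tosylhydrazone of F7 | CC(C)(C)C(=O)OC[C@H](C)[C@@H]1O[C@@](C)(CCO[Si](c2ccccc2)(c2ccccc2)C(C)(C)C)C(=NNS(=O)(=O)c2ccc(C)cc2)[C@H]1C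
F9 | step 12 | saturated oxolane pivalate (pivalate of 20) | CC(C)(C)C(=O)OC[C@H](C)[C@@H]1O[C@@](C)(CCO[Si](c2ccccc2)(c2ccccc2)C(C)(C)C)C[C@H]1C
F10 | step 29 | (E)-vinyl iodide from 25 (iodine on C14) | I/C(C)=C/[C@@H](C)[C@@H](O[Si](CC)(CC)CC)[C@H](C)[C@@H]1O[C@@](C)(CCO[Si](c2ccccc2)(c2ccccc2)C(C)(C)C)C[C@H]1C
F11 | step 29 | (E)-vinyl trimethylstannane from F10 | C[Sn](C)(C)/C(C)=C/[C@@H](C)[C@@H](O[Si](CC)(CC)CC)[C@H](C)[C@@H]1O[C@@](C)(CCO[Si](c2ccccc2)(c2ccccc2)C(C)(C)C)C[C@H]1C
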